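## The problem

The target 20 is a 3-deoxyflavan (rings A, C and B, unprimed locants) bonded through C4 to C8' of an epigallocatechin 3'-O-gallate unit (rings D, F and E, primed locants; galloyl ring G). It has four stereocentres in two isolated pairs: C2 (S) and C4 (R) are 1,3-trans on ring C, and C2' (R) and C3' (R) are cis on ring F. Within a pair one centre can steer the other: ring B at C2 sends a nucleophile to the opposite face of a C4 cation, and ring E at C2' sends a hydride to the opposite face of a C3' ketone. Across the freely rotating C4–C8' bond no such control exists, so each pair needs its own chiral source. The C4–C8' bond is doubly benzylic and is cleaved by protic acid, the C3' gallate hydrolyses or migrates in base, C2' epimerises in base, and the twelve phenols (six in two pyrogallol rings) oxidise in air once free. All phenols must therefore be carried as ethers that come off under neutral conditions at the very end. The feature that allows the key step is ring F: C2' (bearing O1' and ring E) and C3' (bearing the gallate oxygen) are adjacent oxygenated carbons, a 1,2-pattern that polar bond formation cannot join. Because O1' is also the phenolic oxygen of ring D, C2' with ring E can be carried as an aryl 3,4,5-trioxybenzoate and C3' as an aldehyde, and a reducing metal can join the two carbonyl carbons. One protected gallic acid thus supplies both ring E with C2' and ring G.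

## Retrosynthesis

**20 from 19.** The twelve O–benzyl bonds are cut. Benzyl ethers are chosen over silyl, acetal or acyl groups because only hydrogenolysis avoids the acid that breaks C4–C8' and the base that attacks the gallate. The forward step must remove twelve benzyl groups without opening the benzylic C–O bonds of rings C and F.

**19 from 18 and 10.** The O3'–acyl bond is cut, giving the 2',3'-cis alcohol 18 and commercial acid 10. Acylation of a cis flavan-3-ol with retention is standard. Direct esterification of the trans alcohol 16 with inversion is the shorter neighbour, but activation of a trans flavan-3-ol invites elimination and aryl participation, so it is kept only as a fallback.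

**18 from 17 from 16.** The C3'–H bond is cut: the cis alcohol comes from ketone 17 by a bulky hydride entering opposite ring E, and 17 from the trans alcohol 16. This costs two steps but turns the unfavourable cis relationship into a substrate-controlled reduction. The forward steps must not epimerise C2'.

**16 from 14.** The C2'–H and C3'–O bonds are cut, leading back to the planar enol ether 14. A syn hydroboration places boron at C3' (β to O1' and to ring E) and hydrogen at C2'. Since C3' is reset later, the chiral borane only has to set C2'. Dihydroxylation or epoxidation would give a hemiketal at C2' and lose this centre.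

**14 from 13 (key disconnection).** The C2'=C3' bond is cut into two carbonyl groups, the C3' aldehyde and the ring D aryl ester in 13. Cutting O1'–C2' or C4'–C4a' instead would leave the dissonant C2'–C3' diol pattern to be built elsewhere. This cut removes ring F and reduces ring E plus C2' to a galloyl ester. The forward reaction must couple aldehyde and ester within one molecule faster than two aldehydes couple between molecules.

**13 from 11 from 9 and 10.** The aldehyde is traced to the terminal alkene of allyl ester 11 (C=C cleavage), and 11 to phenol 9 and acid 10 (O–acyl bond). The allyl group is inert until needed, and the labile arylacetaldehyde appears only one step before its use.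

**9 from 8 from 7.** The C4a'–CH2 bond is cut by a Claisen transform to allyl ether 8, made from phenol 7. The oxygen that becomes O1' delivers the allyl group to its only free ortho carbon, so the position of the side chain is fixed by the rearrangement and not by a separate aromatic substitution.

**7 from 5 and 6.** The C4–C8' bond is cut into a C4 cation equivalent, the 4-alkoxyflavan 5, and commercial phenol 6. Making this bond early, on a simple phenol, avoids exposing a finished ring F and gallate to Lewis acid. The forward step must select the ring carbon between OH and OBn of 6 and must place the aryl group trans to ring B.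

**5 from 4 from 3 from 2 from 1.** The C3–O bond (radical deoxygenation), the C4–O bond (benzylic oxidation) and the benzyl ethers are removed, leading to (+)-catechin 1. A natural (2S)-5-hydroxyflavanone would be the more direct source of ring C. However, its chelated 5-hydroxyl resists benzylation, and the base needed opens ring C to the chalcone and erases C2. Catechin has no enolisable carbonyl, and its C2 has the spatial arrangement required (the descriptor changes from R to S when the C3 oxygen is removed). Both its tetrabenzyl ether 2 and the C4 alkoxylation to 3 are standard.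

## Roads not taken

**Alternative 1:** The cut is the O1–C8a bond of ring C, with ring A carried as a 5-silyloxycyclohexane-1,3-dione and aromatised late. In the forward key step acid condenses the C2 hydroxyl of the open-chain hydroxy dione A2 with a dione carbonyl to give the vinylogous ester A1, closing ring C without touching C2 or C4.
- Merits: the lower half is octa-O-benzyl epigallocatechin gallate A3 from the chiral pool, so C2', C3' and the ester cost nothing; the ring closure is a simple six-membered condensation.
- Weak points: C2 and C4 must both be set in an acyclic chain, at a C4 attached to the crowded C8' of A3. The C2 carbinol is a benzylic alcohol on a dialkoxyphenyl ring and ionises under the acid that drives the condensation, so its configuration is at risk. Aromatising ring A needs dehydrogenation of a β-silyloxy ketone, which competes with β-elimination of silanol and loss of the C7 oxygen.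
- Comparison: this road is better in that no stereocentre of ring F has to be made, whereas the chosen plan spends four steps after the key step to set C2' and C3' and attach the gallate. The chosen plan offers in return C2 from catechin, C4 from a cation capture steered by C2, and a ring A that is aromatic throughout.

**Alternative 2:** Three bonds of ring C are cut: C4–C4a, C3–C4 and O1–C2. In the forward key step a chiral phosphoric acid condenses phenol A7 (the same compound as 6) with the C8' aldehyde A5, derived from A3, to an ortho-quinone methide intermediate. Styrene A6 traps it in a [4+2] cycloaddition to give A4, which is identical with 19.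
- Merits: it is the most convergent plan, uses A3 intact, and reaches the penultimate compound in one operation, in roughly a third of the steps.
- Weak points: cycloadditions of ortho-quinone methides with styrenes normally pass through an endo transition state and give 2,4-cis chromans, whereas 20 is 2,4-trans. The catalyst must also override a chiral, doubly ortho-substituted aldehyde. The intermediate can be intercepted by a second molecule of A7, and A7 can react para to its hydroxyl, which leads to no quinone methide.
- Comparison: in step economy this road is clearly superior and would be preferred if relative and absolute configuration could be secured. The chosen plan offers in return the predictable trans outcome of cation capture at C4 and a C2 taken from the chiral pool.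

**Alternative 3:** The C3'–C4' and O1'–C2' bonds of ring F are cut. In the forward key step the ortho-quinone methide from the ring D salicyl alcohol A9 adds the Z-styrenylboronate A10 to give the 2',3'-cis C3' boronate A8; oxidation with retention would then give 18.
- Merits: the cis relationship is copied directly from the alkene geometry, the upper half is shared with the chosen plan, and two steps replace four.
- Weak points: ortho-quinone methides need electron-rich partners, and an alkenylboronate is a weak one whose Z isomer is hindered and prone to isomerise. Nothing controls the absolute sense, since the heterodiene is flat and the only chirality is the remote upper flavan. Generating the intermediate needs heat or acid that the C4–C8' bond tolerates poorly.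
- Comparison: this road is better on relative configuration and shorter. The chosen plan offers in return a reagent-controlled hydroboration for the absolute configuration at C2' and a substrate-controlled reduction for the cis relationship.

Key step: step 10

Remarks on the chemistry:
- Bn is benzyl.
- Fl is the upper flavanyl group, (2S)-5,7-bis(benzyloxy)-2-[3,4-bis(benzyloxy)phenyl]chroman-4-yl, bonded through C4 with ring B and the C4 substituent on opposite faces of ring C (2,4-trans). This is the arrangement of 20; the C4 descriptor changes with the ring D substituents.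
- Compounds 6 and 10 are taken as purchased.
- The facial sense of IpcBH2 is assigned by analogy with 1-arylcycloalkenes. Should it prove opposite, the reagent from (−)-α-pinene is used in step 11 without other change.

## Route

Step 1
Reactants: 1 (+)-catechin
Product: 2 (2R,3S)-5,7-bis(benzyloxy)-2-[3,4-bis(benzyloxy)phenyl]chroman-3-ol
Conditions: BnBr, K2CO3, DMF, 0 °C to rt, under argon
Reagents that add atoms: benzyl bromide, BrCc1ccccc1
Why: Williamson etherification; K2CO3 deprotonates the four phenols but not the secondary C3 alcohol, and no enolisable carbonyl is present, so C2 and C3 are untouched.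

Step 2
Reactants: 2 (2R,3S)-5,7-bis(benzyloxy)-2-[3,4-bis(benzyloxy)phenyl]chroman-3-ol
Product: 3 (2R,3S,4S)-5,7-bis(benzyloxy)-2-[3,4-bis(benzyloxy)phenyl]-4-(2-ethoxyethoxy)chroman-3-ol
Conditions: DDQ, 2-ethoxyethanol, CH2Cl2, rt
Reagents that add atoms: 2-ethoxyethanol, CCOCCO
Why: Benzylic oxidation by hydride abstraction at C4 (activated by the 5,7-dialkoxy ring A) and capture of the cation by the alcohol, a standard way to activate C4 of benzylated flavan-3-ols; the alkoxy group should enter trans to ring B, but its configuration is immaterial because C4 is ionised again in step 5.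

Step 3
Reactants: 3 (2R,3S,4S)-5,7-bis(benzyloxy)-2-[3,4-bis(benzyloxy)phenyl]-4-(2-ethoxyethoxy)chroman-3-ol
Product: 4 O-phenyl O-[(2R,3S,4S)-5,7-bis(benzyloxy)-2-[3,4-bis(benzyloxy)phenyl]-4-(2-ethoxyethoxy)chroman-3-yl] carbonothioate
Conditions: PhOC(S)Cl, pyridine, DMAP (cat.), CH2Cl2, 0 °C to rt
Reagents that add atoms: O-phenyl chlorothionoformate, S=C(Cl)Oc1ccccc1
Why: Thioacylation of the secondary alcohol under mild base, which the acid-labile C4 ether tolerates; it prepares the Barton–McCombie deoxygenation.

Step 4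
Reactants: 4 O-phenyl O-[(2R,3S,4S)-5,7-bis(benzyloxy)-2-[3,4-bis(benzyloxy)phenyl]-4-(2-ethoxyethoxy)chroman-3-yl] carbonothioate
Product: 5 (2S,4R)-5,7-bis(benzyloxy)-2-[3,4-bis(benzyloxy)phenyl]-4-(2-ethoxyethoxy)chroman (2,4-trans)
Conditions: Bu3SnH, AIBN (cat.), toluene, 100 °C
Reagents that add atoms: none
Why: Barton–McCombie radical deoxygenation; the C3 radical is reduced by the stannane faster than it can fragment or rearrange, the conditions are neutral, and C2 keeps its spatial arrangement (now described as S).

Step 5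
Reactants: 5 (2S,4R)-5,7-bis(benzyloxy)-2-[3,4-bis(benzyloxy)phenyl]-4-(2-ethoxyethoxy)chroman, 6 3,5-bis(benzyloxy)phenol (excess)
Product: 7 3,5-bis(benzyloxy)-2-Fl-phenol
Conditions: Me3SiOTf, CH2Cl2, −78 °C; 6 in excess
Reagents that add atoms: none
Why: Lewis acid ionisation of the C4 ether and Friedel–Crafts capture of the flavan-4-yl cation, as in interflavan bond formation; the phenol should react at the less hindered, statistically favoured carbon between OH and OBn, and quasi-axial attack on the half-chair cation opposite ring B should give the 2,4-trans product, setting C4 under control of C2.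

Step 6
Reactants: 7 3,5-bis(benzyloxy)-2-Fl-phenol
Product: 8 1-(allyloxy)-3,5-bis(benzyloxy)-2-Fl-benzene
Conditions: allyl bromide, K2CO3, DMF, rt to 50 °C
Reagents that add atoms: allyl bromide, C=CCBr
Why: Williamson etherification of the single free phenol; no other acidic or electrophilic site is present.

Step 7
Reactants: 8 1-(allyloxy)-3,5-bis(benzyloxy)-2-Fl-benzene
Product: 9 2-allyl-3,5-bis(benzyloxy)-6-Fl-phenol
Conditions: N,N-diethylaniline, 190 °C, sealed tube
Reagents that add atoms: none
Why: Aromatic Claisen rearrangement; the [3,3] shift delivers the allyl group to the only unsubstituted ortho carbon and tautomerisation restores the phenol that becomes O1', while the basic amine solvent protects the acid-labile C4–aryl bond.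

Step 8
Reactants: 9 2-allyl-3,5-bis(benzyloxy)-6-Fl-phenol, 10 3,4,5-tris(benzyloxy)benzoic acid
Product: 11 2-allyl-3,5-bis(benzyloxy)-6-Fl-phenyl 3,4,5-tris(benzyloxy)benzoate
Conditions: EDC·HCl, DMAP, CH2Cl2, rt to 40 °C
Reagents that add atoms: none
Why: Steglich esterification through the acylpyridinium ion, which acylates even a phenol with two ortho substituents; this ester carbon becomes C2' and its aryl group ring E.

Step 9
Reactants: 11 2-allyl-3,5-bis(benzyloxy)-6-Fl-phenyl 3,4,5-tris(benzyloxy)benzoate
Product: 13 3,5-bis(benzyloxy)-2-(2-oxoethyl)-6-Fl-phenyl 3,4,5-tris(benzyloxy)benzoate, via vicinal diol 12 (not isolated)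
Conditions: OsO4 (cat.), NaIO4, 2,6-lutidine, dioxane/H2O, rt; crude aldehyde used at once
Reagents that add atoms: osmium tetroxide, O=[Os](=O)(=O)=O (oxygen atoms of 12, replenished from sodium periodate, [Na+].[O-]I(=O)(=O)=O)
Why: Lemieux–Johnson oxidative cleavage; dihydroxylation is selective for the terminal alkene over the alkoxyarenes (which ozone would attack), periodate cleaves the diol with loss of one carbon, and the lutidine buffer spares the aryl ester.

Step 10
Reactants: 13 3,5-bis(benzyloxy)-2-(2-oxoethyl)-6-Fl-phenyl 3,4,5-tris(benzyloxy)benzoate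
Product: 14 5',7'-bis(benzyloxy)-8'-Fl-2'-[3,4,5-tris(benzyloxy)phenyl]-4'H-chromene
Conditions: TiCl3, Zn dust, DME, reflux (low-valent titanium formed first); 13 in DME added slowly by syringe pump (high dilution); aq. K2CO3 work-up
Reagents that add atoms: none
Why: Low-valent titanium from TiCl3 and zinc transfers an electron to the aldehyde, the most easily reduced group, giving a titanium-bound ketyl at C3'. The ketyl carbon adds to the carbonyl carbon of the neighbouring aryl ester (C2'), closing ring F by a 6-exo-trig attack to a titanium 2',3'-diolate, and deoxygenation of this diolate on titanium gives the C2'=C3' enol ether. The closest known reaction type is the McMurry-type intramolecular coupling of an oxo group with an ester, which turns acyloxy carbonyl compounds into benzofurans and keto esters into cyclic enol ethers. No stereocentre is formed, and C2 and C4 of the upper flavan are remote and not enolisable. The selectivity needed is intramolecular cross-coupling over reductive dimerisation of the aldehyde. The ortho placement of the CH2CHO group and the ester on ring D holds the two carbonyls within reach of a six-membered ring, the ester is not reduced on its own, and slow addition keeps the ketyl dilute. Benzyl ethers are inert to the reagent, and the basic work-up protects the acid-labile enol ether.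

Step 11
Reactants: 14 5',7'-bis(benzyloxy)-8'-Fl-2'-[3,4,5-tris(benzyloxy)phenyl]-4'H-chromene
Product: 16 (2'R,3'S)-5',7'-bis(benzyloxy)-8'-Fl-2'-[3,4,5-tris(benzyloxy)phenyl]chroman-3'-ol (2',3'-trans), via C3' alkyl(isopinocampheyl)borane 15 (not isolated)
Conditions: IpcBH2 [from (+)-α-pinene, freed beforehand from its TMEDA adduct with BF3·OEt2], THF, −25 °C to 0 °C; then NaOH, H2O2, 0 °C to rt
Reagents that add atoms: hydrogen peroxide, OO; monoisopinocampheylborane, C[C@H]1[C@H](B)C[C@@H]2C[C@H]1C2(C)C (its boron and isopinocampheyl group stay only in 15)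
Why: Asymmetric hydroboration of a trisubstituted alkene and oxidation with retention; boron goes to C3' (β to O1' and to ring E) and H and B add syn, so the alcohol is 2',3'-trans, and the chiral borane, by analogy with 1-arylcycloalkenes, should deliver hydrogen to the face of C2' that gives 2'R.

Step 12
Reactants: 16 (2'R,3'S)-5',7'-bis(benzyloxy)-8'-Fl-2'-[3,4,5-tris(benzyloxy)phenyl]chroman-3'-ol
Product: 17 (2'R)-5',7'-bis(benzyloxy)-8'-Fl-2'-[3,4,5-tris(benzyloxy)phenyl]chroman-3'-one
Conditions: Dess–Martin periodinane, wet CH2Cl2, rt; used without delay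
Reagents that add atoms: none
Why: Dess–Martin oxidation under near-neutral conditions, the standard entry to flavan-3-ones from trans flavan-3-ols; short contact time and the absence of base should keep the enolisable C2' centre intact.

Step 13
Reactants: 17 (2'R)-5',7'-bis(benzyloxy)-8'-Fl-2'-[3,4,5-tris(benzyloxy)phenyl]chroman-3'-one
Product: 18 (2'R,3'R)-5',7'-bis(benzyloxy)-8'-Fl-2'-[3,4,5-tris(benzyloxy)phenyl]chroman-3'-ol (2',3'-cis)
Conditions: LiBH(s-Bu)3, LiBr, THF, −78 °C
Reagents that add atoms: none
Why: Substrate-controlled reduction with a bulky hydride, which attacks the ketone from the face opposite the pseudo-equatorial ring E and gives the axial, cis alcohol, as in the conversion of the catechin into the epicatechin series; C3' is set by C2'.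

Step 14
Reactants: 18 (2'R,3'R)-5',7'-bis(benzyloxy)-8'-Fl-2'-[3,4,5-tris(benzyloxy)phenyl]chroman-3'-ol, 10 3,4,5-tris(benzyloxy)benzoic acid
Product: 19 (2'R,3'R)-5',7'-bis(benzyloxy)-8'-Fl-2'-[3,4,5-tris(benzyloxy)phenyl]chroman-3'-yl 3,4,5-tris(benzyloxy)benzoate (dodeca-O-benzyl ether of 20)
Conditions: EDC·HCl, DMAP, CH2Cl2, 0 °C to rt
Reagents that add atoms: none
Why: Steglich esterification with retention at C3', the usual way to attach a protected galloyl group to a cis flavan-3-ol; the mild base does not epimerise C2'.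

Step 15
Reactants: 19 dodeca-O-benzyl ether of 20
Product: 20 (2R,3R)-8-[(2S,4R)-2-(3,4-dihydroxyphenyl)-5,7-dihydroxychroman-4-yl]-5,7-dihydroxy-2-(3,4,5-trihydroxyphenyl)chroman-3-yl 3,4,5-trihydroxybenzoate
Conditions: H2 (1 atm), Pd(OH)2/C, THF/MeOH, rt; filtration and freeze-drying under argon
Reagents that add atoms: none
Why: Hydrogenolysis of the twelve benzyl ethers under neutral conditions, as used for the last step of oligomeric flavan-3-ol syntheses; the cyclic benzylic C–O bonds, the C4–C8' bond and the ester should survive.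

## Compound list

1 | (+)-catechin, (2R,3S)-2-(3,4-dihydroxyphenyl)chroman-3,5,7-triol | O[C@H]1Cc2c(O)cc(O)cc2O[C@@H]1c1ccc(O)c(O)c1 | starting material
2 | (2R,3S)-5,7-bis(benzyloxy)-2-[3,4-bis(benzyloxy)phenyl]chroman-3-ol | O[C@H]1Cc2c(OCc9ccccc9)cc(OCc9ccccc9)cc2O[C@@H]1c1ccc(OCc9ccccc9)c(OCc9ccccc9)c1 | intermediate
3 | (2R,3S,4S)-5,7-bis(benzyloxy)-2-[3,4-bis(benzyloxy)phenyl]-4-(2-ethoxyethoxy)chroman-3-ol | O[C@H]1[C@@H](OCCOCC)c2c(OCc9ccccc9)cc(OCc9ccccc9)cc2O[C@@H]1c1ccc(OCc9ccccc9)c(OCc9ccccc9)c1 | intermediate
4 | O-phenyl O-[(2R,3S,4S)-5,7-bis(benzyloxy)-2-[3,4-bis(benzyloxy)phenyl]-4-(2-ethoxyethoxy)chroman-3-yl] carbonothioate | S=C(Oc1ccccc1)O[C@H]1[C@@H](OCCOCC)c2c(OCc9ccccc9)cc(OCc9ccccc9)cc2O[C@@H]1c1ccc(OCc9ccccc9)c(OCc9ccccc9)c1 | intermediate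
5 | (2S,4R)-5,7-bis(benzyloxy)-2-[3,4-bis(benzyloxy)phenyl]-4-(2-ethoxyethoxy)chroman (2,4-trans) | CCOCCO[C@@H]1C[C@@H](c2ccc(OCc9ccccc9)c(OCc9ccccc9)c2)Oc2cc(OCc9ccccc9)cc(OCc9ccccc9)c21 | intermediate
6 | 3,5-bis(benzyloxy)phenol | Oc1cc(OCc9ccccc9)cc(OCc9ccccc9)c1 | starting material
7 | 3,5-bis(benzyloxy)-2-Fl-phenol (Fl ortho to OH, between OH and OBn) | Oc1cc(OCc9ccccc9)cc(OCc9ccccc9)c1[C@@H]1C[C@@H](c2ccc(OCc9ccccc9)c(OCc9ccccc9)c2)Oc2cc(OCc9ccccc9)cc(OCc9ccccc9)c21 | intermediate
8 | 1-(allyloxy)-3,5-bis(benzyloxy)-2-Fl-benzene | C=CCOc1cc(OCc9ccccc9)cc(OCc9ccccc9)c1[C@@H]1C[C@@H](c2ccc(OCc9ccccc9)c(OCc9ccccc9)c2)Oc2cc(OCc9ccccc9)cc(OCc9ccccc9)c21 | intermediate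
9 | 2-allyl-3,5-bis(benzyloxy)-6-Fl-phenol | C=CCc1c(OCc9ccccc9)cc(OCc9ccccc9)c([C@@H]2C[C@@H](c3ccc(OCc9ccccc9)c(OCc9ccccc9)c3)Oc3cc(OCc9ccccc9)cc(OCc9ccccc9)c32)c1O | intermediate
10 | 3,4,5-tris(benzyloxy)benzoic acid | O=C(O)c1cc(OCc9ccccc9)c(OCc9ccccc9)c(OCc9ccccc9)c1 | starting material
11 | 2-allyl-3,5-bis(benzyloxy)-6-Fl-phenyl 3,4,5-tris(benzyloxy)benzoate | C=CCc1c(OCc9ccccc9)cc(OCc9ccccc9)c([C@@H]2C[C@@H](c3ccc(OCc9ccccc9)c(OCc9ccccc9)c3)Oc3cc(OCc9ccccc9)cc(OCc9ccccc9)c32)c1OC(=O)c1cc(OCc9ccccc9)c(OCc9ccccc9)c(OCc9ccccc9)c1 | intermediate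
12 | 3,5-bis(benzyloxy)-2-(2,3-dihydroxypropyl)-6-Fl-phenyl 3,4,5-tris(benzyloxy)benzoate (both carbinol epimers) | OCC(O)Cc1c(OCc9ccccc9)cc(OCc9ccccc9)c([C@@H]2C[C@@H](c3ccc(OCc9ccccc9)c(OCc9ccccc9)c3)Oc3cc(OCc9ccccc9)cc(OCc9ccccc9)c32)c1OC(=O)c1cc(OCc9ccccc9)c(OCc9ccccc9)c(OCc9ccccc9)c1 | intermediate
13 | 3,5-bis(benzyloxy)-2-(2-oxoethyl)-6-Fl-phenyl 3,4,5-tris(benzyloxy)benzoate | O=CCc1c(OCc9ccccc9)cc(OCc9ccccc9)c([C@@H]2C[C@@H](c3ccc(OCc9ccccc9)c(OCc9ccccc9)c3)Oc3cc(OCc9ccccc9)cc(OCc9ccccc9)c32)c1OC(=O)c1cc(OCc9ccccc9)c(OCc9ccccc9)c(OCc9ccccc9)c1 | intermediate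
14 | 5',7'-bis(benzyloxy)-8'-Fl-2'-[3,4,5-tris(benzyloxy)phenyl]-4'H-chromene | C1(c2cc(OCc9ccccc9)c(OCc9ccccc9)c(OCc9ccccc9)c2)=CCc2c(OCc9ccccc9)cc(OCc9ccccc9)c([C@@H]3C[C@@H](c4ccc(OCc9ccccc9)c(OCc9ccccc9)c4)Oc4cc(OCc9ccccc9)cc(OCc9ccccc9)c43)c2O1 | intermediate
15 | C3' alkyl(isopinocampheyl)borane from syn addition to 14 (boron and the new C2' hydrogen on the same face, ring F configured as in 16) | C[C@H]1[C@H](B[C@H]2Cc3c(OCc9ccccc9)cc(OCc9ccccc9)c([C@@H]4C[C@@H](c5ccc(OCc9ccccc9)c(OCc9ccccc9)c5)Oc5cc(OCc9ccccc9)cc(OCc9ccccc9)c54)c3O[C@@H]2c2cc(OCc9ccccc9)c(OCc9ccccc9)c(OCc9ccccc9)c2)C[C@@H]2C[C@H]1C2(C)C | intermediate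
16 | (2'R,3'S)-5',7'-bis(benzyloxy)-8'-Fl-2'-[3,4,5-tris(benzyloxy)phenyl]chroman-3'-ol (2',3'-trans) | O[C@H]1Cc2c(OCc9ccccc9)cc(OCc9ccccc9)c([C@@H]3C[C@@H](c4ccc(OCc9ccccc9)c(OCc9ccccc9)c4)Oc4cc(OCc9ccccc9)cc(OCc9ccccc9)c43)c2O[C@@H]1c1cc(OCc9ccccc9)c(OCc9ccccc9)c(OCc9ccccc9)c1 | intermediate
17 | (2'R)-5',7'-bis(benzyloxy)-8'-Fl-2'-[3,4,5-tris(benzyloxy)phenyl]chroman-3'-one | O=C1Cc2c(OCc9ccccc9)cc(OCc9ccccc9)c([C@@H]3C[C@@H](c4ccc(OCc9ccccc9)c(OCc9ccccc9)c4)Oc4cc(OCc9ccccc9)cc(OCc9ccccc9)c43)c2O[C@@H]1c1cc(OCc9ccccc9)c(OCc9ccccc9)c(OCc9ccccc9)c1 | intermediate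
18 | (2'R,3'R)-5',7'-bis(benzyloxy)-8'-Fl-2'-[3,4,5-tris(benzyloxy)phenyl]chroman-3'-ol (2',3'-cis) | O[C@@H]1Cc2c(OCc9ccccc9)cc(OCc9ccccc9)c([C@@H]3C[C@@H](c4ccc(OCc9ccccc9)c(OCc9ccccc9)c4)Oc4cc(OCc9ccccc9)cc(OCc9ccccc9)c43)c2O[C@@H]1c1cc(OCc9ccccc9)c(OCc9ccccc9)c(OCc9ccccc9)c1 | intermediate
19 | (2'R,3'R)-5',7'-bis(benzyloxy)-8'-Fl-2'-[3,4,5-tris(benzyloxy)phenyl]chroman-3'-yl 3,4,5-tris(benzyloxy)benzoate | O=C(O[C@@H]1Cc2c(OCc9ccccc9)cc(OCc9ccccc9)c([C@@H]3C[C@@H](c4ccc(OCc9ccccc9)c(OCc9ccccc9)c4)Oc4cc(OCc9ccccc9)cc(OCc9ccccc9)c43)c2O[C@@H]1c1cc(OCc9ccccc9)c(OCc9ccccc9)c(OCc9ccccc9)c1)c1cc(OCc9ccccc9)c(OCc9ccccc9)c(OCc9ccccc9)c1 | intermediate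
20 | (2R,3R)-8-[(2S,4R)-2-(3,4-dihydroxyphenyl)-5,7-dihydroxychroman-4-yl]-5,7-dihydroxy-2-(3,4,5-trihydroxyphenyl)chroman-3-yl 3,4,5-trihydroxybenzoate | O=C(O[C@@H]1Cc2c(O)cc(O)c([C@@H]3C[C@@H](c4ccc(O)c(O)c4)Oc4cc(O)cc(O)c43)c2O[C@@H]1c1cc(O)c(O)c(O)c1)c1cc(O)c(O)c(O)c1 | target

## Step count and risk

Total step count: 15. Longest linear sequence: 15 steps, from 1 to 20; 6 and 10 enter as purchased compounds.

**Step 10 (key step).** The most likely failure is reductive dimerisation of the aldehyde between molecules (pinacol or alkene formation), or its simple reduction, outrunning attack of the ketyl on a hindered, electron-rich aryl ester. Hydrolysis or double-bond migration of the enol ether on the Lewis acidic titanium and zinc salts is the second danger. The fallback sets out from ester 11 and forms the same double bond by olefination and metathesis instead of reductive coupling. Methylenation of the ester carbonyl with Cp2TiMe2 in toluene at about 70 °C should give 2-allyl-3,5-bis(benzyloxy)-6-Fl-phenyl 1-[3,4,5-tris(benzyloxy)phenyl]vinyl ether F1. Ring-closing metathesis of its enol ether and allyl groups with the second-generation Grubbs catalyst RuCl2(=CHPh)(H2IMes)(PCy3) then closes ring F with loss of ethylene, coming back to the route at 14.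

**Step 5.** Two selectivities may be incomplete: attack of the cation at the ring carbon of 6 that lies between the two benzyloxy groups, and attack on the face of the cation next to ring B, giving the 2,4-cis isomer. Loss of a C3 proton to a flavene and self-condensation of the cation with its own ring A can also consume material. The fallback removes the regiochemical question by using a nucleophile with only one kind of ring carbon. Starting from 5, coupling with a large excess of phloroglucinol under the same Lewis acid gives 2-Fl-benzene-1,3,5-triol F2. Benzylation with one equivalent of BnBr and K2CO3 at the unhindered hydroxyl para to Fl gives 5-(benzyloxy)-2-Fl-benzene-1,3-diol F3. Monoallylation of one of the two equivalent hydroxyls flanking Fl gives 3-(allyloxy)-5-(benzyloxy)-2-Fl-phenol F4, and benzylation of the last hydroxyl comes back to the route at 8.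

**Step 11.** Facial selectivity may be poor, because the bulky Fl group sits next to O1' and the alkene is an enol ether, not a plain arylcycloalkene. The hindered borane may also add slowly, and the β-aryloxy borane may open ring F by elimination before it is oxidised. The fallback moves the stereocontrol from the alkene to the ketone. Starting from 14, hydroboration with BH3·THF and oxidation without facial control gives the 2',3'-trans alcohol as a mixture of both trans diastereomers F5. Dess–Martin oxidation gives the ketone as a mixture of C2' epimers F6. Asymmetric transfer hydrogenation with RuCl(p-cymene)(TsDPEN) and HCO2H/Et3N, with the catalyst enantiomer chosen to give the 3'R alcohol, should then proceed under dynamic kinetic resolution: the two ketone epimers interconvert through the enol while the catalyst reduces one of them to the cis alcohol, coming back to the route at 18.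

**Step 12 (with step 13).** Epimerisation at C2' of the ketone (benzylic, α to the carbonyl and to oxygen), enolisation towards C4' and air oxidation of the enol may erode the centre set in step 11 before the hydride arrives. The fallback avoids the ketone. Starting from 16, Mitsunobu esterification with acid 10 (PPh3, DIAD, THF) inverts C3' and installs the gallate in one step, coming back to the route at 19. It makes no compound outside the list (F0); its own weakness, elimination on activating a trans flavan-3-ol, is why it is not the first choice.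

## Further compounds

F1 | step 10 | 2-allyl-3,5-bis(benzyloxy)-6-Fl-phenyl 1-[3,4,5-tris(benzyloxy)phenyl]vinyl ether | C=CCc1c(OCc9ccccc9)cc(OCc9ccccc9)c([C@@H]2C[C@@H](c3ccc(OCc9ccccc9)c(OCc9ccccc9)c3)Oc3cc(OCc9ccccc9)cc(OCc9ccccc9)c32)c1OC(=C)c1cc(OCc9ccccc9)c(OCc9ccccc9)c(OCc9ccccc9)c1
F2 | step 5 | 2-Fl-benzene-1,3,5-triol | Oc1cc(O)c([C@@H]2C[C@@H](c3ccc(OCc9ccccc9)c(OCc9ccccc9)c3)Oc3cc(OCc9ccccc9)cc(OCc9ccccc9)c32)c(O)c1
F3 | step 5 | 5-(benzyloxy)-2-Fl-benzene-1,3-diol | Oc1cc(OCc9ccccc9)cc(O)c1[C@@H]1C[C@@H](c2ccc(OCc9ccccc9)c(OCc9ccccc9)c2)Oc2cc(OCc9ccccc9)cc(OCc9ccccc9)c21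
F4 | step 5 | 3-(allyloxy)-5-(benzyloxy)-2-Fl-phenol | C=CCOc1cc(OCc9ccccc9)cc(O)c1[C@@H]1C[C@@H](c2ccc(OCc9ccccc9)c(OCc9ccccc9)c2)Oc2cc(OCc9ccccc9)cc(OCc9ccccc9)c21
F5 | step 11 | 2',3'-trans-5',7'-bis(benzyloxy)-8'-Fl-2'-[3,4,5-tris(benzyloxy)phenyl]chroman-3'-ol, mixture of the (2'R,3'S) and (2'S,3'R) diastereomers | OC1Cc2c(OCc9ccccc9)cc(OCc9ccccc9)c([C@@H]3C[C@@H](c4ccc(OCc9ccccc9)c(OCc9ccccc9)c4)Oc4cc(OCc9ccccc9)cc(OCc9ccccc9)c43)c2OC1c1cc(OCc9ccccc9)c(OCc9ccccc9)c(OCc9ccccc9)c1
F6 | step 11 | 5',7'-bis(benzyloxy)-8'-Fl-2'-[3,4,5-tris(benzyloxy)phenyl]chroman-3'-one, mixture of C2' epimers | O=C1Cc2c(OCc9ccccc9)cc(OCc9ccccc9)c([C@@H]3C[C@@H](c4ccc(OCc9ccccc9)c(OCc9ccccc9)c4)Oc4cc(OCc9ccccc9)cc(OCc9ccccc9)c43)c2OC1c1cc(OCc9ccccc9)c(OCc9ccccc9)c(OCc9ccccc9)c1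
F0 | step 12 | none | none
A1 | alternative 1 | 2,4-trans 7-silyloxy tetrahydrochromen-5-one with ring C closed, attached at C8' of the perbenzylated lower unit | O=C(O[C@@H]1Cc2c(OCc9ccccc9)cc(OCc9ccccc9)c([C@@H]3C[C@@H](c4ccc(OCc9ccccc9)c(OCc9ccccc9)c4)OC4=C3C(=O)CC(O[Si](C)(C)C(C)(C)C)C4)c2O[C@@H]1c1cc(OCc9ccccc9)c(OCc9ccccc9)c(OCc9ccccc9)c1)c1cc(OCc9ccccc9)c(OCc9ccccc9)c(OCc9ccccc9)c1
A2 | alternative 1 | open-chain hydroxy dione: C8' substituent 1-(2,6-dioxo-4-silyloxycyclohexyl)-3-hydroxy-3-[3,4-bis(benzyloxy)phenyl]propyl on the perbenzylated lower unit | O=C(O[C@@H]1Cc2c(OCc9ccccc9)cc(OCc9ccccc9)c([C@H](C[C@H](O)c3ccc(OCc9ccccc9)c(OCc9ccccc9)c3)C3C(=O)CC(O[Si](C)(C)C(C)(C)C)CC3=O)c2O[C@@H]1c1cc(OCc9ccccc9)c(OCc9ccccc9)c(OCc9ccccc9)c1)c1cc(OCc9ccccc9)c(OCc9ccccc9)c(OCc9ccccc9)c1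
A3 | alternative 1 | octa-O-benzyl-(−)-epigallocatechin gallate | O=C(O[C@@H]1Cc2c(OCc9ccccc9)cc(OCc9ccccc9)cc2O[C@@H]1c1cc(OCc9ccccc9)c(OCc9ccccc9)c(OCc9ccccc9)c1)c1cc(OCc9ccccc9)c(OCc9ccccc9)c(OCc9ccccc9)c1
A4 | alternative 2 | dodeca-O-benzyl ether of the target (identical with 19) | O=C(O[C@@H]1Cc2c(OCc9ccccc9)cc(OCc9ccccc9)c([C@@H]3C[C@@H](c4ccc(OCc9ccccc9)c(OCc9ccccc9)c4)Oc4cc(OCc9ccccc9)cc(OCc9ccccc9)c43)c2O[C@@H]1c1cc(OCc9ccccc9)c(OCc9ccccc9)c(OCc9ccccc9)c1)c1cc(OCc9ccccc9)c(OCc9ccccc9)c(OCc9ccccc9)c1
A5 | alternative 2 | octa-O-benzyl-(−)-epigallocatechin gallate 8'-carbaldehyde | O=C(O[C@@H]1Cc2c(OCc9ccccc9)cc(OCc9ccccc9)c(C=O)c2O[C@@H]1c1cc(OCc9ccccc9)c(OCc9ccccc9)c(OCc9ccccc9)c1)c1cc(OCc9ccccc9)c(OCc9ccccc9)c(OCc9ccccc9)c1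
A6 | alternative 2 | 3,4-bis(benzyloxy)styrene | C=Cc1ccc(OCc9ccccc9)c(OCc9ccccc9)c1
A7 | alternative 2 | 3,5-bis(benzyloxy)phenol (identical with 6) | Oc1cc(OCc9ccccc9)cc(OCc9ccccc9)c1
A8 | alternative 3 | perbenzylated 2',3'-cis flavan C3' pinacol boronate bearing Fl at C8' | CC1(C)OB([C@@H]2Cc3c(OCc9ccccc9)cc(OCc9ccccc9)c([C@@H]4C[C@@H](c5ccc(OCc9ccccc9)c(OCc9ccccc9)c5)Oc5cc(OCc9ccccc9)cc(OCc9ccccc9)c54)c3O[C@@H]2c2cc(OCc9ccccc9)c(OCc9ccccc9)c(OCc9ccccc9)c2)OC1(C)C
A9 | alternative 3 | 3,5-bis(benzyloxy)-2-(hydroxymethyl)-6-Fl-phenol (ring D salicyl alcohol) | OCc1c(OCc9ccccc9)cc(OCc9ccccc9)c([C@@H]2C[C@@H](c3ccc(OCc9ccccc9)c(OCc9ccccc9)c3)Oc3cc(OCc9ccccc9)cc(OCc9ccccc9)c32)c1O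
A10 | alternative 3 | (Z)-2-[3,4,5-tris(benzyloxy)phenyl]ethenylboronic acid pinacol ester | CC1(C)OB(/C=C\c2cc(OCc9ccccc9)c(OCc9ccccc9)c(OCc9ccccc9)c2)OC1(C)C
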